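**Plan**

1. Numbering: the left unit is a 1,2,3,4-tetrahydrophenanthren-2-one (rings A and B aromatic; ring C = C1(Me2)–C2(=O)–C3(ketal)–C4(H,O)–C4a–C10a). The right phenanthrene is primed; O2' sits on C3 and O3' on C4.
2. Cuts, in order: O2'–C3 (ketal exchange), C10a–C1 (ring C), O3'–C4 (carbene O–H insertion), C2–C3 (ester alkylidenation). Ring B is cut at C8a–C9 back to an open-chain keto diester on ring A. The right phenanthrene is cut at C4a'–C4b' (Suzuki) and C9'–C10' (amide-directed cyclisation).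
3. Forward: the ring B benzannulation delivers O9, H10, an oxygen on C10a and the CH2CO2Me arm on C4a in one operation. Then follow the aryl triflate diazoester, union with the right-hand phenol at C4, ester → Z-enol ether → α-keto dimethyl ketal, ring C, the dioxane ring, and unmasking.
4. Enabling feature: C2 lies between the ketal carbon C3 and C1, so C1–H is its only enolisable position. C10a of ring B, ortho to the C4a arm and 1,6 to C1, carries the benzannulation oxygen as a triflate. Palladium joins C1 to C10a, a site meta to the ring-B oxygen that electrophilic substitution cannot address, closing ring C and creating the quaternary carbon.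
5. Stereochemistry: C4 (S) comes from a catalyst-controlled asymmetric O–H insertion. C3 (S) is relayed from C4 in the ketal exchange: in closed ring C the C4 aryloxy group is pseudo-axial (bay-region contact with H5), so the dioxane can only close cis.

Key step: step 21

Assumption: compounds 1, 2, 5, 13, 19 and 28 are purchased, and the ligand enantiomer in step 17 is the one that delivers the (S)-ether.

Abbreviations in names: NpL = 7-methoxy-6-methyl-4-[(methylsulfonyl)oxy]-2-[(trifluoromethylsulfonyl)oxy]naphthalen-1-yl (its C1, C2, C4 become C4a, C10a, C9 of the left unit). PhR = 9-methoxy-2,6-bis(methoxymethoxy)-1,7-dimethylphenanthren-3-yl.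

**Route**

Step 1
Reactants: 1 2-(3-methoxy-4-methylphenyl)acetic acid; 2 Meldrum's acid (2,2-dimethyl-1,3-dioxane-4,6-dione)
Product: 4 methyl 4-(3-methoxy-4-methylphenyl)-3-oxobutanoate, via acyl Meldrum's acid 3 (not isolated)
Conditions: DCC, DMAP, CH2Cl2, 0 °C to rt; then MeOH, reflux
Reagents that add atoms: methanol, CO
Why: Oikawa–Yonemitsu acylation of Meldrum's acid and methanolysis through the acylketene should give the β-keto ester without touching the arene.

Step 2
Reactants: 4 methyl 4-(3-methoxy-4-methylphenyl)-3-oxobutanoate; 5 methyl bromoacetate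
Product: 6 dimethyl 3-(3-methoxy-4-methylphenyl)-4-oxohexanedioate (racemic)
Conditions: LiN(iPr)2 (2.2 equiv), THF, −78 to 0 °C; then 5, −78 to 0 °C
Reagents that add atoms: none
Why: β-Keto ester dianion alkylation: the benzylic γ-carbanion is the more reactive site and should undergo SN2 with the bromo ester; the stereocentre formed is erased in step 3.

Step 3
Reactants: 6 dimethyl 3-(3-methoxy-4-methylphenyl)-4-oxohexanedioate
Product: 8 5-hydroxy-8-methoxy-7-methylnaphtho[2,1-b]furan-2(1H)-one, via naphthalene-1,3-diol ester 7 (not isolated)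
Conditions: conc. H2SO4, 0 °C to rt; then TsOH (cat.), toluene, 80 °C
Reagents that add atoms: none
Why: Intramolecular Friedel–Crafts acylation para to the ring-A methoxyl and enolisation build aromatic ring B (naphthoresorcinol-type benzannulation); the C10a hydroxyl then lactonises onto the adjacent ester arm, leaving only the C9 hydroxyl free.

Step 4
Reactants: 8 5-hydroxy-8-methoxy-7-methylnaphtho[2,1-b]furan-2(1H)-one
Product: 9 8-methoxy-7-methyl-2-oxo-1,2-dihydronaphtho[2,1-b]furan-5-yl methanesulfonate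
Conditions: MsCl, pyridine, CH2Cl2, 0 °C
Reagents that add atoms: methanesulfonyl chloride, CS(=O)(=O)Cl
Why: Sulfonylation of the only free hydroxyl; pyridine is too weak a base to enolise the lactone, and the mesylate makes ring B electron-poor for the later acid steps.

Step 5
Reactants: 9 8-methoxy-7-methyl-2-oxo-1,2-dihydronaphtho[2,1-b]furan-5-yl methanesulfonate
Product: 11 methyl 2-(NpL)acetate, via sodium naphtholate 10 (not isolated)
Conditions: NaOMe (1.05 equiv), THF–MeOH, −20 °C; then PhNTf2, −20 °C to rt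
Reagents that add atoms: sodium methoxide, [Na+].[O-]C; N-phenylbis(trifluoromethanesulfonimide), O=S(=O)(N(c1ccccc1)S(=O)(=O)C(F)(F)F)C(F)(F)F
Why: Methoxide opens the aryl ester (lactone) far faster than it attacks the mesylate, and the released naphtholate should be trapped in situ as the triflate; the methoxyl introduced here is the future ketal methoxyl.

Step 6
Reactants: 11 methyl 2-(NpL)acetate
Product: 12 methyl 2-diazo-2-(NpL)acetate
Conditions: 4-AcNHC6H4SO2N3, DBU, MeCN, 0 °C to rt
Reagents that add atoms: 4-acetamidobenzenesulfonyl azide, CC(=O)Nc1ccc(cc1)S(=O)(=O)N=[N+]=[N-]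
Why: Regitz diazo transfer to an arylacetate enolate is standard and tolerates aryl sulfonates.

Step 7
Reactants: 13 4-bromo-2,3-dimethylphenol
Product: 14 5-bromo-2-hydroxy-3,4-dimethylbenzaldehyde
Conditions: MgCl2, Et3N, (CH2O)n, MeCN, reflux
Reagents that add atoms: paraformaldehyde (as formaldehyde), C=O
Why: Magnesium phenoxide ortho-formylation (Casnati–Skattebøl) can only go to the single free ortho position, which becomes C3'.

Step 8
Reactants: 14 5-bromo-2-hydroxy-3,4-dimethylbenzaldehyde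
Product: 15 5-bromo-2-(methoxymethoxy)-3,4-dimethylbenzaldehyde
Conditions: NaH, MOMCl, DMF, 0 °C
Reagents that add atoms: chloromethyl methyl ether, COCCl
Why: Williamson-type acetalisation of the phenoxide; this oxygen (next to the methyl group) is the future O2'.

Step 9
Reactants: 15 5-bromo-2-(methoxymethoxy)-3,4-dimethylbenzaldehyde
Product: 17 5-bromo-2-(methoxymethoxy)-3,4-dimethylphenol, via aryl formate 16 (not isolated)
Conditions: mCPBA, CH2Cl2, rt; then K2CO3, MeOH, rt
Reagents that add atoms: 3-chloroperoxybenzoic acid, OOC(=O)c1cccc(Cl)c1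
Why: Dakin-type Baeyer–Villiger oxidation (aryl migration in an alkoxy-substituted benzaldehyde) and formate methanolysis should give the catechol with its two oxygens differentiated.

Step 10
Reactants: 17 5-bromo-2-(methoxymethoxy)-3,4-dimethylphenol
Product: 18 1-(benzyloxy)-5-bromo-2-(methoxymethoxy)-3,4-dimethylbenzene
Conditions: BnBr, K2CO3, DMF, rt
Reagents that add atoms: benzyl bromide, BrCc1ccccc1
Why: Williamson etherification; benzyl masks the future O3' through the basic steps and is removable in the presence of MOM.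

Step 11
Reactants: 19 4-hydroxy-3-methylbenzoic acid
Product: 20 N,N-diethyl-4-hydroxy-3-methylbenzamide
Conditions: Et2NH, EDC·HCl, HOBt, CH2Cl2, rt
Reagents that add atoms: diethylamine, CCNCC
Why: Carbodiimide amidation; the acid is activated in preference to the phenol.

Step 12
Reactants: 20 N,N-diethyl-4-hydroxy-3-methylbenzamide
Product: 21 N,N-diethyl-4-(methoxymethoxy)-3-methylbenzamide
Conditions: MOMCl, iPr2NEt, CH2Cl2, 0 °C to rt
Reagents that add atoms: chloromethyl methyl ether, COCCl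
Why: Standard MOM protection of the future O6'.

Step 13
Reactants: 21 N,N-diethyl-4-(methoxymethoxy)-3-methylbenzamide
Product: 22 [2-(diethylcarbamoyl)-5-(methoxymethoxy)-4-methylphenyl]boronic acid
Conditions: s-BuLi, TMEDA, THF, −78 °C; B(OMe)3; aq. NH4Cl
Reagents that add atoms: trimethyl borate, COB(OC)OC; water, O
Why: Directed ortho-metalation: the tertiary amide is the stronger director and the position next to H (not next to the methyl group) is lithiated, then borylated.

Step 14
Reactants: 18 1-(benzyloxy)-5-bromo-2-(methoxymethoxy)-3,4-dimethylbenzene; 22 [2-(diethylcarbamoyl)-5-(methoxymethoxy)-4-methylphenyl]boronic acid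
Product: 23 5'-(benzyloxy)-N,N-diethyl-5,4'-bis(methoxymethoxy)-4,2',3'-trimethyl-[1,1'-biphenyl]-2-carboxamide
Conditions: Pd(OAc)2 (5 mol%), SPhos, K3PO4, toluene–H2O, 90 °C
Reagents that add atoms: none
Why: Suzuki–Miyaura coupling with a dialkylbiarylphosphine handles the tri-ortho-substituted biaryl and fixes the C4a'–C4b' bond without any regiochemical choice.

Step 15
Reactants: 23 5'-(benzyloxy)-N,N-diethyl-5,4'-bis(methoxymethoxy)-4,2',3'-trimethyl-[1,1'-biphenyl]-2-carboxamide
Product: 25 3-(benzyloxy)-9-methoxy-2,6-bis(methoxymethoxy)-1,7-dimethylphenanthrene, via lithium phenanthren-9-olate 24 (not isolated)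
Conditions: LiN(iPr)2 (3 equiv), THF, 0 °C to rt; then Me2SO4, DMPU, 0 °C to rt
Reagents that add atoms: dimethyl sulfate, COS(=O)(=O)OC
Why: Amide-directed remote (lateral) metalation of the 2'-methyl group and attack on the amide give the 9-phenanthrolate (directed remote metalation–cyclisation); the hard electrophile in DMPU should methylate on oxygen.

Step 16
Reactants: 25 3-(benzyloxy)-9-methoxy-2,6-bis(methoxymethoxy)-1,7-dimethylphenanthrene
Product: 26 9-methoxy-2,6-bis(methoxymethoxy)-1,7-dimethylphenanthren-3-ol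
Conditions: H2 (1 atm), Pd/C, EtOAc, rt
Reagents that add atoms: none
Why: Hydrogenolysis of the benzyl ether is much faster than reduction of the phenanthrene 9,10-bond and frees O3' only.

Step 17
Reactants: 12 methyl 2-diazo-2-(NpL)acetate; 26 9-methoxy-2,6-bis(methoxymethoxy)-1,7-dimethylphenanthren-3-ol
Product: 27 methyl (2S)-2-(NpL)-2-(PhR-oxy)acetate
Conditions: PdCl2(PhCN)2 (5 mol%), chiral spiro bis(oxazoline) ligand (6 mol%), Na[B(3,5-(CF3)2C6H3)4] (12 mol%), 5 Å MS, CHCl3, 25 °C
Reagents that add atoms: none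
Why: Catalytic asymmetric carbene O–H insertion of an aryldiazoacetate into a phenol through a divalent palladium carbene; the chiral ligand sphere controls the proton transfer that sets C4 as S, and because only O3' is free the regiochemistry of the later dioxane is fixed here.

Step 18
Reactants: 27 methyl (2S)-2-(NpL)-2-(PhR-oxy)acetate; 28 1,1-dibromo-2-methylpropane
Product: 29 (1S,2Z)-2-methoxy-4-methyl-1-(NpL)-1-(PhR-oxy)pent-2-ene
Conditions: Zn, PbCl2 (cat.), TiCl4, TMEDA, THF, 25 °C; basic work-up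
Reagents that add atoms: none
Why: Takai–Utimoto alkylidenation turns the ester carbonyl into the Z-enol ether under non-basic conditions, so the acidic C4–H stereocentre is untouched and the ester methoxyl is kept on C3.

Step 19
Reactants: 29 (1S,2Z)-2-methoxy-4-methyl-1-(NpL)-1-(PhR-oxy)pent-2-ene
Product: 31 (1S)-2,2-dimethoxy-4-methyl-1-(NpL)-1-(PhR-oxy)pentan-3-ol (both carbinol epimers), via methoxy epoxide 30 (not isolated)
Conditions: DMDO (1.05 equiv), acetone–MeOH, −40 to 0 °C
Reagents that add atoms: dimethyldioxirane, CC1(C)OO1; methanol, CO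
Why: Epoxidation of the electron-rich enol ether (much faster than arene oxidation) and SN1-type methanolysis at the acetal carbon should give the α-hydroxy dimethyl ketal; the new carbinol centre is oxidised away in step 20.

Step 20
Reactants: 31 (1S)-2,2-dimethoxy-4-methyl-1-(NpL)-1-(PhR-oxy)pentan-3-ol
Product: 32 (1S)-2,2-dimethoxy-4-methyl-1-(NpL)-1-(PhR-oxy)pentan-3-one
Conditions: DMP, NaHCO3, CH2Cl2, rt
Reagents that add atoms: none
Why: Dess–Martin oxidation of a hindered secondary alcohol under buffered conditions; C4 is now flanked by a ketal and cannot epimerise.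

Step 21
Reactants: 32 (1S)-2,2-dimethoxy-4-methyl-1-(NpL)-1-(PhR-oxy)pentan-3-one
Product: 33 (4S)-3,3,6-trimethoxy-1,1,7-trimethyl-2-oxo-4-(PhR-oxy)-1,2,3,4-tetrahydrophenanthren-9-yl methanesulfonate
Conditions: Pd2(dba)3 (5 mol%), Xantphos (12 mol%), K3PO4 (3 equiv), toluene, 100 °C
Reagents that add atoms: none
Why: Zerovalent palladium inserts into the C10a–OTf bond, the phosphate base forms the enolate at C1 (the only enolisable position, since C3 is a ketal), and reductive elimination from the C-bound palladium enolate forms the C10a–C1 bond. The closest known reaction type is the Buchwald–Hartwig–Miura ketone α-arylation in its intramolecular form, which is established for quaternary benzylic carbons. Ring C closes as a six-membered ring by C–C reductive elimination from a seven-membered arylpalladium enolate palladacycle (a 6-enolexo closure at C1). No new stereocentre is formed, because C1 carries two methyl groups, and C4 stays S because it has no acidic hydrogen. The step needs triflate-over-mesylate selectivity, which the large rate difference in oxidative addition with this ligand should secure, and reductive elimination over β-hydride elimination, which the wide-bite-angle ligand favours. The regiochemistry at the arene, meta to the ring-B oxygen, is secured by where the benzannulation placed the leaving group.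

Step 22
Reactants: 33 (4S)-3,3,6-trimethoxy-1,1,7-trimethyl-2-oxo-4-(PhR-oxy)-1,2,3,4-tetrahydrophenanthren-9-yl methanesulfonate
Product: 34 (4S)-4-[(2,6-dihydroxy-9-methoxy-1,7-dimethylphenanthren-3-yl)oxy]-3,3,6-trimethoxy-1,1,7-trimethyl-2-oxo-1,2,3,4-tetrahydrophenanthren-9-yl methanesulfonate
Conditions: HCl (cat.), MeOH, 40 °C
Reagents that add atoms: none
Why: Acid-catalysed acetal exchange with methanol removes both MOM ethers; the dimethyl ketal only exchanges degenerately in methanol, and the mesyloxy-substituted ring B keeps the benzylic C4–O bond from ionising.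

Step 23
Reactants: 34 (4S)-4-[(2,6-dihydroxy-9-methoxy-1,7-dimethylphenanthren-3-yl)oxy]-3,3,6-trimethoxy-1,1,7-trimethyl-2-oxo-1,2,3,4-tetrahydrophenanthren-9-yl methanesulfonate
Product: 35 actephilol C 9-O-methanesulfonate (cis-fused dioxane; C3 S and C4 S)
Conditions: CSA (0.2 equiv), 5 Å MS, toluene, 60 °C
Reagents that add atoms: none
Why: Intramolecular acid-catalysed transketalisation, with methanol taken up by the sieves, closes the dioxane; C4 controls C3, because the pseudo-axial C4 aryloxy group (bay-region strain with H5) lets O2' reach the C3 oxocarbenium ion only from its own face, giving the cis-fused ketal.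

Step 24
Reactants: 35 actephilol C 9-O-methanesulfonate
Product: 36 actephilol C
Conditions: LiN(iPr)2 (4 equiv), THF, −78 °C; aq. NH4Cl
Reagents that add atoms: none
Why: Deprotonation of the mesyl methyl group and E1cB loss of sulfene free the C9 phenol at low temperature without acid or nucleophile; the ketone has no α-hydrogen and the ketal is base-stable.

**Compound list**

1 | 2-(3-methoxy-4-methylphenyl)acetic acid | COc1cc(CC(=O)O)ccc1C | starting material
2 | Meldrum's acid | CC1(C)OC(=O)CC(=O)O1 | starting material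
3 | 5-[1-hydroxy-2-(3-methoxy-4-methylphenyl)ethylidene]-2,2-dimethyl-1,3-dioxane-4,6-dione | COc1cc(CC(O)=C2C(=O)OC(C)(C)OC2=O)ccc1C | intermediate (not isolated)
4 | methyl 4-(3-methoxy-4-methylphenyl)-3-oxobutanoate | COc1cc(CC(=O)CC(=O)OC)ccc1C | intermediate
5 | methyl bromoacetate | COC(=O)CBr | starting material
6 | dimethyl 3-(3-methoxy-4-methylphenyl)-4-oxohexanedioate (racemic) | COc1cc(C(CC(=O)OC)C(=O)CC(=O)OC)ccc1C | intermediate
7 | methyl 2-(2,4-dihydroxy-7-methoxy-6-methylnaphthalen-1-yl)acetate | COc1cc2c(CC(=O)OC)c(O)cc(O)c2cc1C | intermediate (not isolated)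
8 | 5-hydroxy-8-methoxy-7-methylnaphtho[2,1-b]furan-2(1H)-one | COc1cc2c3CC(=O)Oc3cc(O)c2cc1C | intermediate
9 | 8-methoxy-7-methyl-2-oxo-1,2-dihydronaphtho[2,1-b]furan-5-yl methanesulfonate | COc1cc2c3CC(=O)Oc3cc(OS(C)(=O)=O)c2cc1C | intermediate
10 | sodium 7-methoxy-1-(2-methoxy-2-oxoethyl)-6-methyl-4-[(methylsulfonyl)oxy]naphthalen-2-olate | [Na+].COc1cc2c(CC(=O)OC)c([O-])cc(OS(C)(=O)=O)c2cc1C | intermediate (not isolated)
11 | methyl 2-(NpL)acetate | COc1cc2c(CC(=O)OC)c(OS(=O)(=O)C(F)(F)F)cc(OS(C)(=O)=O)c2cc1C | intermediate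
12 | methyl 2-diazo-2-(NpL)acetate | COc1cc2c(C(=[N+]=[N-])C(=O)OC)c(OS(=O)(=O)C(F)(F)F)cc(OS(C)(=O)=O)c2cc1C | intermediate
13 | 4-bromo-2,3-dimethylphenol | Cc1c(C)c(Br)ccc1O | starting material
14 | 5-bromo-2-hydroxy-3,4-dimethylbenzaldehyde | Cc1c(C)c(Br)cc(C=O)c1O | intermediate
15 | 5-bromo-2-(methoxymethoxy)-3,4-dimethylbenzaldehyde | Cc1c(C)c(Br)cc(C=O)c1OCOC | intermediate
16 | 5-bromo-2-(methoxymethoxy)-3,4-dimethylphenyl formate | Cc1c(C)c(Br)cc(OC=O)c1OCOC | intermediate (not isolated)
17 | 5-bromo-2-(methoxymethoxy)-3,4-dimethylphenol | Cc1c(C)c(Br)cc(O)c1OCOC | intermediate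
18 | 1-(benzyloxy)-5-bromo-2-(methoxymethoxy)-3,4-dimethylbenzene | Cc1c(C)c(Br)cc(OCc2ccccc2)c1OCOC | intermediate
19 | 4-hydroxy-3-methylbenzoic acid | Cc1cc(C(=O)O)ccc1O | starting material
20 | N,N-diethyl-4-hydroxy-3-methylbenzamide | CCN(CC)C(=O)c1ccc(O)c(C)c1 | intermediate
21 | N,N-diethyl-4-(methoxymethoxy)-3-methylbenzamide | CCN(CC)C(=O)c1ccc(OCOC)c(C)c1 | intermediate
22 | [2-(diethylcarbamoyl)-5-(methoxymethoxy)-4-methylphenyl]boronic acid | CCN(CC)C(=O)c1cc(C)c(OCOC)cc1B(O)O | intermediate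
23 | 5'-(benzyloxy)-N,N-diethyl-5,4'-bis(methoxymethoxy)-4,2',3'-trimethyl-[1,1'-biphenyl]-2-carboxamide | CCN(CC)C(=O)c1cc(C)c(OCOC)cc1-c1cc(OCc2ccccc2)c(OCOC)c(C)c1C | intermediate
24 | lithium 3-(benzyloxy)-2,6-bis(methoxymethoxy)-1,7-dimethylphenanthren-9-olate | [Li+].[O-]c1cc2c(C)c(OCOC)c(OCc3ccccc3)cc2c2cc(OCOC)c(C)cc12 | intermediate (not isolated)
25 | 3-(benzyloxy)-9-methoxy-2,6-bis(methoxymethoxy)-1,7-dimethylphenanthrene | COc1cc2c(C)c(OCOC)c(OCc3ccccc3)cc2c2cc(OCOC)c(C)cc12 | intermediate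
26 | 9-methoxy-2,6-bis(methoxymethoxy)-1,7-dimethylphenanthren-3-ol | COc1cc2c(C)c(OCOC)c(O)cc2c2cc(OCOC)c(C)cc12 | intermediate
27 | methyl (2S)-2-(NpL)-2-(PhR-oxy)acetate | COc1cc2c(C)c(OCOC)c(O[C@@H](c3c(OS(=O)(=O)C(F)(F)F)cc(OS(C)(=O)=O)c4cc(C)c(OC)cc34)C(=O)OC)cc2c2cc(OCOC)c(C)cc12 | intermediate
28 | 1,1-dibromo-2-methylpropane | CC(C)C(Br)Br | starting material
29 | (1S,2Z)-2-methoxy-4-methyl-1-(NpL)-1-(PhR-oxy)pent-2-ene | COc1cc2c(C)c(OCOC)c(O[C@@H](c3c(OS(=O)(=O)C(F)(F)F)cc(OS(C)(=O)=O)c4cc(C)c(OC)cc34)/C(OC)=C/C(C)C)cc2c2cc(OCOC)c(C)cc12 | intermediate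
30 | 2-methoxy-2-[(S)-(NpL)(PhR-oxy)methyl]-3-(propan-2-yl)oxirane (epoxide of 29) | COc1cc2c(C)c(OCOC)c(O[C@@H](c3c(OS(=O)(=O)C(F)(F)F)cc(OS(C)(=O)=O)c4cc(C)c(OC)cc34)C3(OC)OC3C(C)C)cc2c2cc(OCOC)c(C)cc12 | intermediate (not isolated)
31 | (1S)-2,2-dimethoxy-4-methyl-1-(NpL)-1-(PhR-oxy)pentan-3-ol (both carbinol epimers) | COc1cc2c(C)c(OCOC)c(O[C@@H](c3c(OS(=O)(=O)C(F)(F)F)cc(OS(C)(=O)=O)c4cc(C)c(OC)cc34)C(OC)(OC)C(O)C(C)C)cc2c2cc(OCOC)c(C)cc12 | intermediate
32 | (1S)-2,2-dimethoxy-4-methyl-1-(NpL)-1-(PhR-oxy)pentan-3-one | COc1cc2c(C)c(OCOC)c(O[C@@H](c3c(OS(=O)(=O)C(F)(F)F)cc(OS(C)(=O)=O)c4cc(C)c(OC)cc34)C(OC)(OC)C(=O)C(C)C)cc2c2cc(OCOC)c(C)cc12 | intermediate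
33 | (4S)-3,3,6-trimethoxy-1,1,7-trimethyl-2-oxo-4-(PhR-oxy)-1,2,3,4-tetrahydrophenanthren-9-yl methanesulfonate | COc1cc2c3c(cc(OS(C)(=O)=O)c2cc1C)C(C)(C)C(=O)C(OC)(OC)[C@H]3Oc1cc2c(cc(OC)c3cc(C)c(OCOC)cc32)c(C)c1OCOC | intermediate
34 | (4S)-4-[(2,6-dihydroxy-9-methoxy-1,7-dimethylphenanthren-3-yl)oxy]-3,3,6-trimethoxy-1,1,7-trimethyl-2-oxo-1,2,3,4-tetrahydrophenanthren-9-yl methanesulfonate | COc1cc2c3c(cc(OS(C)(=O)=O)c2cc1C)C(C)(C)C(=O)C(OC)(OC)[C@H]3Oc1cc2c(cc(OC)c3cc(C)c(O)cc32)c(C)c1O | intermediate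
35 | actephilol C 9-O-methanesulfonate (cis-fused dioxane; ketal carbon C3 S, C4 S) | COc1cc2c3c(cc(OS(C)(=O)=O)c2cc1C)C(C)(C)C(=O)[C@@]1(OC)Oc2c(cc4c(cc(OC)c5cc(C)c(O)cc54)c2C)O[C@@H]31 | intermediate
36 | actephilol C (cis-fused dioxane; ketal carbon C3 S, C4 S) | COc1cc2c3c(cc(O)c2cc1C)C(C)(C)C(=O)[C@@]1(OC)Oc2c(cc4c(cc(OC)c5cc(C)c(O)cc54)c2C)O[C@@H]31 | target

**Count and risks**

Total step count: 24. Longest linear sequence: 15 steps (13 → 36 through steps 7–10 and 14–24).

Steps most likely to fail: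

- Step 21 (key step). β-Hydride elimination from the tertiary palladium enolate, or slow reductive elimination at the congested quaternary carbon, may outrun ring closure. The fallback sets out from 32. It is silylated (TMSOTf, Et3N, CH2Cl2) to the trimethylsilyl enol ether F1 and brominated (NBS, THF, −78 °C) to the tertiary α-bromo ketone F2. F2 is closed by a nickel-catalysed intramolecular reductive cross-electrophile coupling of the aryl triflate with the α-bromo ketone (NiBr2(dme), 4,4'-di-tert-butyl-2,2'-bipyridine, Zn, DMA, 40 °C). In that coupling a tertiary radical is captured at nickel, so no enolate is needed. The route is rejoined at 33.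

- Step 23. The α-keto ketal may fail to ionise, because the neighbouring carbonyl destabilises the oxocarbenium ion, or the benzylic C4–O bond may ionise instead. The fallback sets out from 34. The ketone is reduced (LiBH4, THF) to the C2 alcohol F3 (carbinol epimers). Its β-hydroxy ketal should exchange readily (CSA, 5 Å MS, CH2Cl2) to the dioxane alcohol F4, cis-fused for the same conformational reason. Parikh–Doering oxidation (SO3·pyridine, DMSO, iPr2NEt) returns the ketone and rejoins the route at 35.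

- Step 18. Alkylidenation of the hindered, Lewis-basic ester may stall, and titanium or zinc salts may ionise the allylic-benzylic C4–O bond of the product. The fallback sets out from 27. Methylenation with Cp2TiMe2 (toluene, 65 °C; Petasis olefination) gives the 2-methoxyallyl ether F5. DMDO in acetone–MeOH gives the primary α,α-dimethoxy alcohol F6, and DMP oxidation gives the non-enolisable aldehyde F7. Addition of iPrMgCl (THF, −78 °C) rejoins the route at 31.

**Further compounds**

F1 | step 21 | trimethylsilyl enol ether of 32, (1S)-2,2-dimethoxy-4-methyl-1-(NpL)-1-(PhR-oxy)-3-(trimethylsilyloxy)pent-3-ene | COc1cc2c(C)c(OCOC)c(O[C@@H](c3c(OS(=O)(=O)C(F)(F)F)cc(OS(C)(=O)=O)c4cc(C)c(OC)cc34)C(OC)(OC)C(O[Si](C)(C)C)=C(C)C)cc2c2cc(OCOC)c(C)cc12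
F2 | step 21 | (1S)-4-bromo-2,2-dimethoxy-4-methyl-1-(NpL)-1-(PhR-oxy)pentan-3-one | COc1cc2c(C)c(OCOC)c(O[C@@H](c3c(OS(=O)(=O)C(F)(F)F)cc(OS(C)(=O)=O)c4cc(C)c(OC)cc34)C(OC)(OC)C(=O)C(C)(C)Br)cc2c2cc(OCOC)c(C)cc12
F3 | step 23 | C2 alcohol of 34 (4S; carbinol epimers) | COc1cc2c3c(cc(OS(C)(=O)=O)c2cc1C)C(C)(C)C(O)C(OC)(OC)[C@H]3Oc1cc2c(cc(OC)c3cc(C)c(O)cc32)c(C)c1O
F4 | step 23 | C2 alcohol of 35 (cis-fused dioxane with the ring-fusion configuration of 35; carbinol epimers) | COc1cc2c3c(cc(OS(C)(=O)=O)c2cc1C)C(C)(C)C(O)[C@@]1(OC)Oc2c(cc4c(cc(OC)c5cc(C)c(O)cc54)c2C)O[C@@H]31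
F5 | step 18 | (1S)-2-methoxy-1-(NpL)-1-(PhR-oxy)prop-2-ene | COc1cc2c(C)c(OCOC)c(O[C@@H](c3c(OS(=O)(=O)C(F)(F)F)cc(OS(C)(=O)=O)c4cc(C)c(OC)cc34)C(OC)=C)cc2c2cc(OCOC)c(C)cc12
F6 | step 18 | (3S)-2,2-dimethoxy-3-(NpL)-3-(PhR-oxy)propan-1-ol | COc1cc2c(C)c(OCOC)c(O[C@@H](c3c(OS(=O)(=O)C(F)(F)F)cc(OS(C)(=O)=O)c4cc(C)c(OC)cc34)C(OC)(OC)CO)cc2c2cc(OCOC)c(C)cc12
F7 | step 18 | (3S)-2,2-dimethoxy-3-(NpL)-3-(PhR-oxy)propanal | COc1cc2c(C)c(OCOC)c(O[C@@H](c3c(OS(=O)(=O)C(F)(F)F)cc(OS(C)(=O)=O)c4cc(C)c(OC)cc34)C(OC)(OC)C=O)cc2c2cc(OCOC)c(C)cc12
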